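The data were computed from invented constants, and the scatter is random.

**What we lack.** We cannot read a flask that was never run, so we must carry its number over from two runs that were.

| flask | substrate | reagent in the second phase | remark | time | volume of the second phase over the first |
|---|---|---|---|---|---|
| Thursday's | 0.10 M | 0.080 M | run made earlier |  |  |
| Monday's | 0.10 M | 0.18 M | run made earlier |  |  |
| flask | 0.10 M | 0.120 M |  | 25 min | 1.0 |

| run | time / min | product / % | idle adduct / % |
|---|---|---|---|
| Thursday's | 1.50 | 0.2 | 0 |
| Thursday's | 3.00 | 1.3 | 0 |
| Thursday's | 6.00 | 2.8 | 1.4 |
| Thursday's | 10.0 | 3.9 | 0 |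
| Thursday's | 20.0 | 10.1 | 0.9 |
| Monday's | 1.50 | 1.8 | 0.4 |
| Monday's | 3.00 | 3.0 | 0 |
| Monday's | 6.00 | 6.1 | 0 |
| Monday's | 10.0 | 9.4 | 1.8 |
| Monday's | 20.0 | 18.6 | 4.0 |

(readings scatter by 0.5 percentage points)

- the product and idle adduct together standing at 25 min, as a percentage of the substrate charged
- the change that raises the amount of product and idle adduct together at 25 min, in percent of the substrate charged most ("none" if none brings more than 2 percentage points) (epsilon / beta / none)
- amount of product and idle adduct together at 25 min, in percent of the substrate charged, after epsilon

**Two ways.** Product readings hold their idle adduct, as the conditions state. We work in powers of ten. From Thursday's run to Monday's, the reagent charge rises by 0.352. Product rises by 0.265 at the last readings and by 0.382 at the fourth. So the last readings give an order in reagent of 0.753, and the fourth give 1.08. Scaled to this flask, with time taken as proportional, the first way gives 17.1% and the second 15.1%. They part.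

**One figure.** We define the yield per reagent-minute as product over reagent charge times time, an apparent second-order constant. Monday's last reading gives 0.0517 M⁻¹ min⁻¹, and its fourth gives 0.0522 M⁻¹ min⁻¹. Thursday's fourth reading gives 0.0488 M⁻¹ min⁻¹, but its last gives 0.0631 M⁻¹ min⁻¹. That last reading stands 1.8 percentage points above Monday's figure, against a scatter of 0.5 points. We distrust it and commit to Monday's figure, which gives 15.5% for this flask. Scaled in proportion, doubling the reagent gives us 31.0%. We place epsilon between 15.5% and that figure: an order near one fits transfer and reaction alike as the rate-limiting step. We choose beta as the safer change, without a reckoned margin over epsilon.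

**The forecast.** It says 19%, from 17% to 21.5%, so our figure lies lower. It picks beta, “whichever step controls the rate”, and puts epsilon at 25%, from 19% to 35%.

**The result.** This flask gives 15.5%, and its yield per reagent-minute is 0.0517 M⁻¹ min⁻¹. Beta gains 12 points and epsilon 10 points, reaching 25.8%.

    reagent in the reaction phase + product ⇌ idle adduct, settled at all times (K = 110 M⁻¹)
    substrate ⇌ dormant form (K = 16.0, k = 6.30 × 10⁻⁴ s⁻¹)
    reagent in the reaction phase ⇌ reagent in the second phase, rate k3*([reagent in the reaction phase] - [reagent in the second phase]/K3) per volume of the first phase (partition coefficient = 2.90, kL = 3.50 × 10⁻⁴ s⁻¹)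
    substrate + reagent in the reaction phase → product (k = 0.180 M⁻¹ s⁻¹)

**The neighbour.** The same charge is read at 1.0 h. Monday's figure gives 37.2%, but that flask holds 27.7%, a yield per reagent-minute of 0.0385 M⁻¹ min⁻¹. Its substrate stands at 4.9% and its dormant form at 67.4%.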